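## Retrosynthetic overview
- The C15–OH comes from chemoselective reduction of a C15 carboxylic acid, which is carried as an allyl ester. The 3‑OAc comes from acetylation of the 3‑OH that the cyclisation sets free.
- Both rings come from one titanocene(III) radical cascade of an acyclic (3R)‑epoxy tetraene that already carries the tiglate. C4–C5 closes ring A, then C10–C9 closes ring B, and loss of a C17 hydrogen gives the 8(17)‑alkene. The conjugated C13=C14 ester is meant to stop the cascade after two rings.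
- The epoxy tiglate comes from Sharpless epoxidation (D‑(−)‑DET) with in‑flask tigloylation of the ω‑(E)‑allylic alcohol. That alcohol comes from SeO2 oxidation of allyl geranylgeranoate.
- Allyl geranylgeranoate comes from HWE olefination of (5E,9E)‑farnesylacetone, which fixes the 13E geometry at the cheapest stage.

Assumption: labdane numbering is used. C18 is the equatorial CH2O on C4 (trans to C20). The target is (3R,4S,5S,9R,10S), which is the ent‑labdane series. Compound 1 is bought as the (5E,9E) isomer.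

## Route

Step 1
Reactants: 1 (5E,9E)-farnesylacetone; 2 allyl diethylphosphonoacetate
Product: 3 allyl (2E,6E,10E)-geranylgeranoate
Conditions: NaH (1.5 equiv), 2 (1.5 equiv), THF, 0 °C to reflux; SiO2 removal of the 2Z ester
Reagents that add atoms: none
Why: Horner–Wadsworth–Emmons olefination of a methyl ketone puts the ester trans to the larger CH2 chain (E:Z about 4:1), and the minor 2Z isomer is removed here, which fixes the later C13=C14 E geometry.

Step 2
Reactants: 3 allyl (2E,6E,10E)-geranylgeranoate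
Product: 4 allyl (2E,6E,10E,14E)-16-hydroxy-3,7,11,15-tetramethylhexadeca-2,6,10,14-tetraenoate
Conditions: SeO2 (0.1 equiv), salicylic acid (0.1 equiv), t‑BuOOH (3 equiv), CH2Cl2, 0 °C to rt, stopped at about 50% conversion, 3 recycled
Reagents that add atoms: tert-butyl hydroperoxide CC(C)(C)OO; selenium dioxide O=[Se]=O
Why: Catalytic SeO2 allylic oxidation (ene reaction, then [2,3]-sigmatropic shift) prefers the electron-rich, least hindered terminal isopropylidene group and oxidises only its E-methyl group, while the conjugated alkene and the allyl-ester alkene are too electron-poor to react.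

Step 3
Reactants: 4 allyl (2E,6E,10E,14E)-16-hydroxy-3,7,11,15-tetramethylhexadeca-2,6,10,14-tetraenoate; 5 tigloyl chloride
Product: 7 allyl (2E,6E,10E)-3,7,11-trimethyl-13-[(2R,3R)-3-methyl-3-(tigloyloxymethyl)oxiran-2-yl]trideca-2,6,10-trienoate, via epoxy alcohol 6 (not isolated)
Conditions: Ti(OiPr)4 (10 mol %), D‑(−)‑DET (12 mol %), t‑BuOOH (2 equiv, decane), 4 Å MS, CH2Cl2, −20 °C; then P(OMe)3; then Et3N (3 equiv), DMAP (cat.), 5 (2 equiv), −20 to 0 °C
Reagents that add atoms: tert-butyl hydroperoxide CC(C)(C)OO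
Why: Katsuki–Sharpless asymmetric epoxidation with in-situ derivatisation touches only the hydroxyl-bearing alkene, D‑(−)‑tartrate gives the (2R,3R)-epoxide of an E-2-methylallylic alcohol (>95% ee) and so sets C3 as R, and the primary alcohol is acylated by 5 once the excess peroxide has been reduced.

Step 4
Reactants: 7 allyl (2E,6E,10E)-3,7,11-trimethyl-13-[(2R,3R)-3-methyl-3-(tigloyloxymethyl)oxiran-2-yl]trideca-2,6,10-trienoate
Product: 11 allyl (13E)-ent-3β-hydroxy-18-tigloyloxylabda-8(17),13-dien-15-oate (3R,4S,5S,9R,10S), via acyclic C4 radical 8 (not isolated), via bicyclic C8 radical 9 (not isolated), via titanium alkoxide 10 (not isolated)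
Conditions: Cp2TiCl2 (3 equiv), Mn dust (8 equiv), dry degassed THF, rt (green Cp2TiCl); 7 added over 30 min (0.05 M), 2 h; aq NaH2PO4 work-up
Reagents that add atoms: none
Why: Proposed new method: Cp2TiCl opens the epoxide homolytically at the more substituted carbon to give tertiary radical 8 with the C3–O bond and its R configuration intact; two chair-like 6-endo-trig closures onto the E-trisubstituted alkenes (C4–C5, then C10–C9) form ring A and ring B in one operation, with the bulky titanoxy group equatorial so that C3 dictates the face, the E geometries giving the trans fusion (H‑5 anti to the C10 methyl) and the equatorial C9 chain, and the freely rotating planar C4 radical (the epoxide C4 centre is erased) placing the larger CH2OTig group equatorial, next to H‑3 and away from the 1,3-diaxial C10 methyl, which gives 4S,5S,9R,10S; the nucleophilic tertiary radical 9 should stop there because 6-endo attack would hit the α-carbon of the enoate (polarity mismatch, loss of conjugation) and 5-exo attack at C13 would build a trans-hydrindane with two adjacent quaternary carbons, so excess Cp2TiCl removes a C17 hydrogen (mixed disproportionation) and gives the exocyclic alkene under anhydrous conditions; the tiglate stays out because its s-trans ester geometry holds the alkene away from C4; the closest known reaction type is the titanocene(III) (Nugent–RajanBabu) radical cyclisation of epoxypolyprenes, which gives 3-hydroxy-8(17)-ene decalins but runs on to a third ring when the next alkene is unconjugated.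

Step 5
Reactants: 11 allyl (13E)-ent-3β-hydroxy-18-tigloyloxylabda-8(17),13-dien-15-oate
Product: 12 allyl (13E)-ent-3β-acetoxy-18-tigloyloxylabda-8(17),13-dien-15-oate
Conditions: Ac2O (3 equiv), pyridine, DMAP (0.1 equiv), CH2Cl2, rt
Reagents that add atoms: acetic anhydride CC(=O)OC(C)=O
Why: DMAP-catalysed acylation of the only free hydroxyl (equatorial 3-OH) touches no stereocentre and leaves the other esters and the alkenes alone.

Step 6
Reactants: 12 allyl (13E)-ent-3β-acetoxy-18-tigloyloxylabda-8(17),13-dien-15-oate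
Product: 13 (13E)-ent-3β-acetoxy-18-tigloyloxylabda-8(17),13-dien-15-oic acid
Conditions: Pd(PPh3)4 (5 mol %), morpholine (5 equiv), THF, rt; 5% citric acid work-up
Reagents that add atoms: none
Why: In this Tsuji–Trost-type Pd(0) deallylation only the allyl ester can ionise to a π-allyl complex, which morpholine traps, so the acetate, the neopentyl tiglate and all the alkenes survive.

Step 7
Reactants: 13 (13E)-ent-3β-acetoxy-18-tigloyloxylabda-8(17),13-dien-15-oic acid
Product: 15 (13E)-ent-3β-acetoxy-18-tigloyloxylabda-8(17),13-dien-15-ol (target), via mixed anhydride 14 (not isolated)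
Conditions: i‑BuOCOCl (1.1 equiv), N‑methylmorpholine (1.1 equiv), THF, −15 °C, 15 min; then NaBH4 (3 equiv) in H2O, 0 °C, 20 min
Reagents that add atoms: none
Why: In this mixed carbonic anhydride activation and borohydride reduction, hydride attacks only the activated acyl carbon (1,4-attack is blocked by the β,β-disubstitution), the plain acetate and tiglate are inert at 0 °C, and the E geometry is kept.

## Compound list
1 | (5E,9E)-farnesylacetone | CC(=O)CC/C=C(C)/CC/C=C(C)/CCC=C(C)C | starting material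
2 | allyl diethylphosphonoacetate | C=CCOC(=O)CP(=O)(OCC)OCC | starting material
3 | allyl (2E,6E,10E)-geranylgeranoate | CC(C)=CCC/C(C)=C/CC/C(C)=C/CC/C(C)=C/C(=O)OCC=C | intermediate
4 | allyl (2E,6E,10E,14E)-16-hydroxy-3,7,11,15-tetramethylhexadeca-2,6,10,14-tetraenoate | OC/C(C)=C/CC/C(C)=C/CC/C(C)=C/CC/C(C)=C/C(=O)OCC=C | intermediate
5 | tigloyl chloride, (E)-2-methylbut-2-enoyl chloride | C/C=C(C)/C(=O)Cl | starting material
6 | allyl (2E,6E,10E)-13-[(2R,3R)-3-(hydroxymethyl)-3-methyloxiran-2-yl]-3,7,11-trimethyltrideca-2,6,10-trienoate (not isolated) | OC[C@@]1(C)O[C@@H]1CC/C(C)=C/CC/C(C)=C/CC/C(C)=C/C(=O)OCC=C | intermediate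
7 | (2R,3R)-epoxy tiglate of 6 | C/C=C(C)/C(=O)OC[C@@]1(C)O[C@@H]1CC/C(C)=C/CC/C(C)=C/CC/C(C)=C/C(=O)OCC=C | intermediate
8 | acyclic tertiary C4 radical, (3R)-O-TiCp2Cl (not isolated) | C/C=C(C)/C(=O)OC[C](C)[C@H](O[Ti](Cl)(C1C=CC=C1)C1C=CC=C1)CC/C(C)=C/CC/C(C)=C/CC/C(C)=C/C(=O)OCC=C | intermediate
9 | bicyclic tertiary C8 radical, 3-O-TiCp2Cl (not isolated) | C[C]1CC[C@H]2[C@@](C)(CC[C@@H](O[Ti](Cl)(C3C=CC=C3)C3C=CC=C3)[C@]2(C)COC(=O)/C(C)=C/C)[C@@H]1CC/C(C)=C/C(=O)OCC=C | intermediate
10 | titanium(IV) alkoxide of 11 (not isolated) | C=C1CC[C@H]2[C@@](C)(CC[C@@H](O[Ti](Cl)(C3C=CC=C3)C3C=CC=C3)[C@]2(C)COC(=O)/C(C)=C/C)[C@@H]1CC/C(C)=C/C(=O)OCC=C | intermediate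
11 | allyl (13E)-ent-3β-hydroxy-18-tigloyloxylabda-8(17),13-dien-15-oate, (3R,4S,5S,9R,10S) | C=C1CC[C@H]2[C@@](C)(CC[C@@H](O)[C@]2(C)COC(=O)/C(C)=C/C)[C@@H]1CC/C(C)=C/C(=O)OCC=C | intermediate
12 | allyl (13E)-ent-3β-acetoxy-18-tigloyloxylabda-8(17),13-dien-15-oate | C=C1CC[C@H]2[C@@](C)(CC[C@@H](OC(C)=O)[C@]2(C)COC(=O)/C(C)=C/C)[C@@H]1CC/C(C)=C/C(=O)OCC=C | intermediate
13 | (13E)-ent-3β-acetoxy-18-tigloyloxylabda-8(17),13-dien-15-oic acid | C=C1CC[C@H]2[C@@](C)(CC[C@@H](OC(C)=O)[C@]2(C)COC(=O)/C(C)=C/C)[C@@H]1CC/C(C)=C/C(=O)O | intermediate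
14 | isobutyl carbonic mixed anhydride of 13 (not isolated) | C=C1CC[C@H]2[C@@](C)(CC[C@@H](OC(C)=O)[C@]2(C)COC(=O)/C(C)=C/C)[C@@H]1CC/C(C)=C/C(=O)OC(=O)OCC(C)C | intermediate
15 | (13E)-ent-3β-acetoxy-18-tigloyloxylabda-8(17),13-dien-15-ol, (3R,4S,5S,9R,10S) | C=C1CC[C@H]2[C@@](C)(CC[C@@H](OC(C)=O)[C@]2(C)COC(=O)/C(C)=C/C)[C@@H]1CC/C(C)=C/CO | target

## Step count and risks
Total step count: 7. Longest linear sequence: 7.

**Step 4 (highest risk).** The C8 radical may still close a third ring onto the enoate. The cascade may stop early. The C4 centre may form as a mixture.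

The fallback sets out from 1 and comes back at 12. It keeps every alkene out of the side chain during the cascade and builds C13=C14 afterwards.
- SeO2/t‑BuOOH on 1 gives the ω-hydroxy ketone (5E,9E,13E)-15-hydroxy-6,10,14-trimethylpentadeca-5,9,13-trien-2-one F1.
- D‑(−)‑DET epoxidation gives the (2R,3R)-epoxy alcohol ketone F2, which 5 acylates in the flask to the keto epoxy tiglate F3.
- Cp2TiCl closes both rings to the bicyclic hydroxy ketone F4. A saturated keto chain offers the C8 radical nothing to add to.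
- Ac2O gives the keto acetate F5.
- The HWE reaction with 2 is then run last and gives 12. The 13Z isomer must now be separated on advanced material.

**Step 2.** Conversion is low, the internal alkenes may also be attacked, and over-oxidation is possible.

The fallback sets out from 3 and comes back at 4. It replaces C–H oxidation by cutting off the chain end and rebuilding it.
- NBS in aqueous THF adds to the terminal alkene and gives the racemic 14-bromo-15-hydroxy ester F6.
- DBU closes it to the racemic 14,15-epoxide F7.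
- H5IO6 cleaves this to the C14 aldehyde F8.
- 2-(Triphenylphosphoranylidene)propanal in hot toluene gives the (14E)-2-methyl enal F9.
- NaBH4/CeCl3 reduces the enal to 4.

**Step 7.** Some 1,4-reduction or ester loss may occur on hydride treatment of the activated acid.

The fallback sets out from 13 and comes back at 15. It passes through the aldehyde oxidation level.
- EtSH, EDC and DMAP give the S-ethyl thioester F10.
- Et3SiH with Pd/C (Fukuyama reduction) gives the (13E)-enal F11.
- Luche reduction (NaBH4, CeCl3, MeOH, 0 °C) gives 15 by clean 1,2-attack.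

## Further compounds
F1 | step 4 | (5E,9E,13E)-15-hydroxy-6,10,14-trimethylpentadeca-5,9,13-trien-2-one | CC(=O)CC/C=C(C)/CC/C=C(C)/CC/C=C(C)/CO
F2 | step 4 | (2R,3R)-epoxy alcohol ketone | OC[C@@]1(C)O[C@@H]1CC/C(C)=C/CC/C(C)=C/CCC(C)=O
F3 | step 4 | keto epoxy tiglate | C/C=C(C)/C(=O)OC[C@@]1(C)O[C@@H]1CC/C(C)=C/CC/C(C)=C/CCC(C)=O
F4 | step 4 | ent-3β-hydroxy-18-tigloyloxy-14,15-dinorlabd-8(17)-en-13-one | C=C1CC[C@H]2[C@@](C)(CC[C@@H](O)[C@]2(C)COC(=O)/C(C)=C/C)[C@@H]1CCC(C)=O
F5 | step 4 | ent-3β-acetoxy-18-tigloyloxy-14,15-dinorlabd-8(17)-en-13-one | C=C1CC[C@H]2[C@@](C)(CC[C@@H](OC(C)=O)[C@]2(C)COC(=O)/C(C)=C/C)[C@@H]1CCC(C)=O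
F6 | step 2 | allyl (2E,6E,10E)-14-bromo-15-hydroxy-3,7,11,15-tetramethylhexadeca-2,6,10-trienoate (racemic) | CC(C)(O)C(Br)CC/C(C)=C/CC/C(C)=C/CC/C(C)=C/C(=O)OCC=C
F7 | step 2 | allyl (2E,6E,10E)-14,15-epoxy-3,7,11,15-tetramethylhexadeca-2,6,10-trienoate (racemic) | CC1(C)OC1CC/C(C)=C/CC/C(C)=C/CC/C(C)=C/C(=O)OCC=C
F8 | step 2 | allyl (2E,6E,10E)-3,7,11-trimethyl-14-oxotetradeca-2,6,10-trienoate | O=CCC/C(C)=C/CC/C(C)=C/CC/C(C)=C/C(=O)OCC=C
F9 | step 2 | allyl (2E,6E,10E,14E)-3,7,11,15-tetramethyl-16-oxohexadeca-2,6,10,14-tetraenoate | O=C/C(C)=C/CC/C(C)=C/CC/C(C)=C/CC/C(C)=C/C(=O)OCC=C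
F10 | step 7 | S-ethyl (13E)-ent-3β-acetoxy-18-tigloyloxylabda-8(17),13-dien-15-thioate | C=C1CC[C@H]2[C@@](C)(CC[C@@H](OC(C)=O)[C@]2(C)COC(=O)/C(C)=C/C)[C@@H]1CC/C(C)=C/C(=O)SCC
F11 | step 7 | (13E)-ent-3β-acetoxy-18-tigloyloxylabda-8(17),13-dien-15-al | C=C1CC[C@H]2[C@@](C)(CC[C@@H](OC(C)=O)[C@]2(C)COC(=O)/C(C)=C/C)[C@@H]1CC/C(C)=C/C=O
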